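**Retrosynthetic overview**
- The target is the 7-O-acetate of a threo-(7R,8R) 8-O-4′ neolignan. The acetate C–O bond and the C7–aryl bond are cut together, giving (3,4,5-trimethoxyphenyl)magnesium bromide, an (R)-2-aryloxypropanal and Ac2O, which are joined in one flask.
- Enabling feature: the C8 ether oxygen lies α to the C7 carbonyl and between the two ortho-methoxy groups of the 2,6-dimethoxy-4-propenylphenyl ring. This O,O-donor set lets Mg(II) clamp O=C7–C8–O into a five-membered chelate, so the single C8 stereocentre dictates C7 (threo).
- The aldehyde comes from ethyl (S)-lactate: Mitsunobu etherification with the (E)-propenyl phenol (inversion, giving 8R), then DIBAL-H half-reduction.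
- The (E)-propenyl phenol comes from commercial 4-allyl-2,6-dimethoxyphenol by Ru–H isomerisation; the Grignard reagent from 5-bromo-1,2,3-trimethoxybenzene.
- No ring is formed; both benzene rings are bought intact. The order of events is alkene geometry, C8–O bond, C7 oxidation level, then C7–aryl and C7–OAc together.

Key step: step 5

Remark: neolignan numbering is used (C7 = benzylic acetoxy carbon, C8 = methyl-bearing ether carbon); the SMILES encodes (7R,8R), the threo series.

**Step 1**
Reactants: 1 4-allyl-2,6-dimethoxyphenol
Product: 2 (E)-2,6-dimethoxy-4-(prop-1-en-1-yl)phenol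
Conditions: [RuClH(CO)(PPh3)3] (2 mol%), toluene, 80 °C
Reagents that add atoms: none
Why: Ruthenium-hydride-catalysed alkene isomerisation (hydrometalation/β-hydride elimination) should move the terminal double bond into conjugation with the arene and settle at the thermodynamically favoured E-isomer, from which residual Z-isomer can be removed by crystallisation or AgNO3–silica chromatography.

**Step 2**
Reactants: 2 (E)-2,6-dimethoxy-4-(prop-1-en-1-yl)phenol; 3 ethyl (S)-lactate
Product: 4 ethyl (2R)-2-{2,6-dimethoxy-4-[(E)-prop-1-en-1-yl]phenoxy}propanoate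
Conditions: PPh3, DIAD, THF, 0 °C → rt
Reagents that add atoms: none
Why: Mitsunobu etherification, in which the acidic 2,6-dimethoxyphenol should displace the phosphonium-activated lactate hydroxyl by SN2 with inversion, so that the (S)-lactate carbon becomes the (R)-configured C8 of the target.

**Step 3**
Reactants: 4 ethyl (2R)-2-{2,6-dimethoxy-4-[(E)-prop-1-en-1-yl]phenoxy}propanoate
Product: 6 (2R)-2-{2,6-dimethoxy-4-[(E)-prop-1-en-1-yl]phenoxy}propanal, via aluminium hemiacetal 5 (not isolated)
Conditions: DIBAL-H (1.1 equiv), CH2Cl2, −78 °C; MeOH, then aq. Rochelle salt, −78 °C → rt; crude aldehyde used at once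
Reagents that add atoms: none
Why: Partial reduction of an ester with DIBAL-H, in which the tetrahedral aluminium hemiacetal 5 is held at −78 °C by chelation to the α-aryloxy oxygen and should collapse to the aldehyde only on work-up, leaving C8 untouched provided the crude aldehyde is not chromatographed.

**Step 4**
Reactants: 7 5-bromo-1,2,3-trimethoxybenzene
Product: 8 (3,4,5-trimethoxyphenyl)magnesium bromide (titrated THF solution)
Conditions: Mg turnings, I2 (cat.), THF, reflux
Reagents that add atoms: magnesium, [Mg]
Why: Grignard reagent formation by oxidative insertion of magnesium into the aryl C–Br bond should proceed normally for this electron-rich bromide and fixes the nucleophilic site at the carbon para to the central methoxy group.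

**Step 5**
Reactants: 6 (2R)-2-{2,6-dimethoxy-4-[(E)-prop-1-en-1-yl]phenoxy}propanal; 8 (3,4,5-trimethoxyphenyl)magnesium bromide
Product: 10 (1R,2R)-2-{2,6-dimethoxy-4-[(E)-prop-1-en-1-yl]phenoxy}-1-(3,4,5-trimethoxyphenyl)propyl acetate, via bromomagnesium alkoxide 9 (not isolated)
Conditions: 6, MgBr2·OEt2 (2 equiv), CH2Cl2, −78 °C; 8 (1.5 equiv, minimum THF), −78 °C; then Ac2O (5 equiv), DMAP (0.2 equiv), −78 → 0 °C; aq. NaHCO3
Reagents that add atoms: acetic anhydride, CC(=O)OC(C)=O
Why: The Grignard reagent adds 1,2 to the aldehyde held in a Cram chelate, in which Mg bridges the C7 carbonyl oxygen and the C8 aryloxy oxygen (five-membered O=C7–C8–O–Mg array, backed by an ortho-methoxy oxygen of the same ring), and the resulting bromomagnesium alkoxide 9 is acetylated in the same flask by Ac2O/DMAP. The closest known reaction type is the chelation-controlled addition of Grignard reagents to α-alkoxy aldehydes with in situ O-acylation of the magnesium alkoxide. No ring of the target is closed; the chelate is transient. The new stereocentre C7 is controlled by the existing (R)-C8 centre: in the chelate the C8 methyl group shields one carbonyl face, the aryl group enters from the face of the C8 hydrogen, and this gives the (7R,8R) threo relationship. The step needs diastereofacial selectivity (threo over erythro), secured by the bidentate ether donor set, pre-complexation with MgBr2·OEt2 and a weakly coordinating solvent at −78 °C; it also needs addition to outrun enolisation at C8, secured by the low basicity of the aryl Grignard reagent and the low temperature. The propenyl group, the aryl methyl ethers and the C8–O aryl ether are inert to both reagents, so the one operation should form the C–C bond, set C7, install the acetate and deliver the target.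

**Compound list**
1 | 4-allyl-2,6-dimethoxyphenol | C=CCc1cc(OC)c(O)c(OC)c1 | starting material
2 | (E)-2,6-dimethoxy-4-(prop-1-en-1-yl)phenol | C/C=C/c1cc(OC)c(O)c(OC)c1 | intermediate
3 | ethyl (S)-lactate | CCOC(=O)[C@H](C)O | starting material
4 | ethyl (2R)-2-{2,6-dimethoxy-4-[(E)-prop-1-en-1-yl]phenoxy}propanoate | C/C=C/c1cc(OC)c(O[C@H](C)C(=O)OCC)c(OC)c1 | intermediate
5 | diisobutylaluminium ethyl hemiacetal of 4 (O-aluminated, mixture at the hemiacetal carbon) | C/C=C/c1cc(OC)c(O[C@H](C)C(OCC)O[Al](CC(C)C)CC(C)C)c(OC)c1 | intermediate
6 | (2R)-2-{2,6-dimethoxy-4-[(E)-prop-1-en-1-yl]phenoxy}propanal | C/C=C/c1cc(OC)c(O[C@H](C)C=O)c(OC)c1 | intermediate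
7 | 5-bromo-1,2,3-trimethoxybenzene | COc1cc(Br)cc(OC)c1OC | starting material
8 | (3,4,5-trimethoxyphenyl)magnesium bromide | COc1cc([Mg]Br)cc(OC)c1OC | intermediate
9 | bromomagnesium (1R,2R)-2-{2,6-dimethoxy-4-[(E)-prop-1-en-1-yl]phenoxy}-1-(3,4,5-trimethoxyphenyl)propan-1-olate | C/C=C/c1cc(OC)c(O[C@H](C)[C@H](O[Mg]Br)c2cc(OC)c(OC)c(OC)c2)c(OC)c1 | intermediate
10 | (1R,2R)-2-{2,6-dimethoxy-4-[(E)-prop-1-en-1-yl]phenoxy}-1-(3,4,5-trimethoxyphenyl)propyl acetate | C/C=C/c1cc(OC)c(O[C@H](C)[C@H](OC(C)=O)c2cc(OC)c(OC)c(OC)c2)c(OC)c1 | target

**Totals**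
Total step count: 5. Longest linear sequence: 4 (steps 1, 2, 3, 5); step 4 is a one-step side branch.

**Steps most likely to fail**

Step 5. Chelation may be incomplete, so that open-chain Felkin–Anh addition erodes the facial selectivity, and the acetylation of the magnesium alkoxide may stall. The fallback sets out from compound 4 and comes back at compound 10. Ester 4 is converted with MeNHOMe·HCl/iPrMgCl (THF, −20 °C) into the Weinreb amide F1. Grignard reagent 8 (THF, −20 → 0 °C, dilute HCl quench) then forms the same aryl–C7 bond by acyl substitution and gives the aryl ketone F2. Reduction with L-Selectride (THF, −78 °C) should follow the polar Felkin–Anh course, with hydride anti to the C8–O bond, to give the threo alcohol F3. Ac2O, pyridine and DMAP (CH2Cl2, 0 °C) then give 10.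

Step 3. Over-reduction to the primary alcohol and loss of configurational purity at C8 by enolisation of the α-aryloxy aldehyde during work-up are the concerns. The fallback sets out from compound 4 and comes back at compound 6. Ester 4 is reduced fully with LiAlH4 (THF, 0 °C) to the primary alcohol F4, which is configurationally stable and can be purified. It is oxidised with Dess–Martin periodinane (NaHCO3, CH2Cl2, 0 °C) to 6 immediately before step 5.

Step 2. The di-ortho-substituted phenol may couple slowly, so that elimination of the activated lactate and incomplete inversion compete. The fallback sets out from compound 3 and comes back at compound 4. Ethyl (S)-lactate 3 is converted with TsCl, Et3N and DMAP (CH2Cl2, 0 °C) into the tosylate F5. Phenol 2 with K2CO3 in MeCN at 60 °C should displace it by SN2 with inversion to give 4.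

**Further compounds**
F1 | step 5 | (2R)-2-{2,6-dimethoxy-4-[(E)-prop-1-en-1-yl]phenoxy}-N-methoxy-N-methylpropanamide | C/C=C/c1cc(OC)c(O[C@H](C)C(=O)N(C)OC)c(OC)c1
F2 | step 5 | (2R)-2-{2,6-dimethoxy-4-[(E)-prop-1-en-1-yl]phenoxy}-1-(3,4,5-trimethoxyphenyl)propan-1-one | C/C=C/c1cc(OC)c(O[C@H](C)C(=O)c2cc(OC)c(OC)c(OC)c2)c(OC)c1
F3 | step 5 | (1R,2R)-2-{2,6-dimethoxy-4-[(E)-prop-1-en-1-yl]phenoxy}-1-(3,4,5-trimethoxyphenyl)propan-1-ol | C/C=C/c1cc(OC)c(O[C@H](C)[C@H](O)c2cc(OC)c(OC)c(OC)c2)c(OC)c1
F4 | step 3 | (2R)-2-{2,6-dimethoxy-4-[(E)-prop-1-en-1-yl]phenoxy}propan-1-ol | C/C=C/c1cc(OC)c(O[C@H](C)CO)c(OC)c1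
F5 | step 2 | ethyl (2S)-2-(p-toluenesulfonyloxy)propanoate | CCOC(=O)[C@H](C)OS(=O)(=O)c1ccc(C)cc1
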